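## The problem

Target 35 is the 15-O-icosanoate of (13E)-cleroda-3,13-diene-15,16-diol. It is a trans-fused decalin (ring A C1–C5/C10, ring B C5–C10) with methyl groups C17 on C8, C18 on C4, C19 on C5 and C20 on C9, and a chain C11–C16 on C9. Here α means the face that carries C19 and β the face that carries H10. Ring B holds four contiguous stereocentres (5R, 8R, 9S, 10R). Two are quaternary (C5, C9), and their methyl groups C19 and C20 are syn-diaxial, while C17 is equatorial and cis to C20. The side chain has no stereocentre, so absolute configuration must enter through the decalin. C5 and C10 can then steer C9 through the conformation of a substituent on C10, and the axial C20 can steer C8 by blocking the α face. The C13=C14 alkene is trisubstituted, has (E) geometry and carries two allylic CH2O groups that differ only in acylation, so its geometry must come from a stereospecific C–C bond formation and O16 must be freed last without disturbing the ester. The C3=C4 alkene and the allylic ester do not survive hydrogenation or strong acid, which fixes the order of events. The enabling feature is the pair C5 (quaternary: C19 and the ring B bond to C6) and C10 (H and the ring B bond to C9) with these two ring B bonds trans on ring A. This is the imprint of a suprafacial [4+2] addition to an (E)-2-methyl-2-enal whose formyl carbon is C6 and whose β-substituent is C9, and a 1-oxygenated diene leaves oxygen on C4, where a ketone can later deliver both C18 and the C3=C4 alkene.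

## Retrosynthesis

**O16–Si and C12–C13.** Target 35 is traced to its silyl ether 34, and 34 is cut between C12 and C13 into the decalin iodide 26 and the alkenyl iodide 32 (sp3–sp2 cross-coupling through alkylzinc 33). Olefination of a C13 ketone would have to distinguish two CH2X substituents and offers no geometric control, whereas the coupling transfers the geometry of 32 unchanged. The cut separates all four stereocentres (in 26) from the whole functionalised chain (in 32). The forward reaction must retain alkene geometry, tolerate an ester and a silyl ether, and avoid β-hydride elimination.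

**The C4 fragment.** Iodide 32 is cut at the ester C–O bond into alcohol 30 and icosanoic acid 31. Alcohol 30 is traced to alkynol 28 by removing H and I across the alkyne (hydroxyl-directed trans-hydroalumination through alanate 29, then iodinolysis), and 28 to but-2-yne-1,4-diol 27. Silylating one hydroxyl first decides which oxygen directs the hydride, so the iodine lands on the carbon that becomes C13 and the two oxygens are differentiated from the outset.

**C12 and C4–C18.** Iodide 26 comes from alcohol 25 and ester 24. In 24 the C4–C18 bond is cut to give enol triflate 23, which comes from ketone 21 through enolate 22, and 21 from alcohol 20 and silyl ether 19. Because C5 is quaternary, the ketone can enolise only toward C3, so the alkene can appear only at C3=C4. Addition of a methyl nucleophile followed by dehydration would give exo/endo mixtures, would generate a cation beside a quaternary carbon and would not tolerate the ester.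

**C8–C17.** The C8 methine of 19 is traced to the exocyclic alkene 18, cut at C8=C17 to ketone 17 and then to alcohol 16. This postpones C8 until C9 exists, so that the axial C20 can direct hydrogen to the β face. It also makes the configuration of the carbinol in 16 irrelevant.

**C8–C9 (ring B).** Hydroxy ester 16 is cut between C8 and C9 to the aldehyde (Z)-enoate 15 (ketyl–olefin radical cyclisation). Alkylating a C8 ketone at C9 would require regiocontrolled enolisation, and a cationic closure would endanger the silyl ether. The radical closure forms the quaternary C9 directly from a trigonal carbon, and the (Z) geometry fixes the rotamer about C10–C9 by allylic strain and so determines which substituent of C9 becomes axial. The precursor is monocyclic and carries only the stereocentres of the cycloaddition.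

**The two arms.** Aldehyde 15 comes from acetal 14. In 14 the C9–C20 bond is cut (syn-carbocupration through alkenylcuprate 13) to ynoate 12. Ynoate 12 is cut at C11–C12 (acylation of acetylide 11) and C9–C11 (dibromo-olefination) to dibromoalkene 10 and aldehyde 9, which comes from alcohol 8. Alcohol 8 arises from 7 by one hydrogenation that saturates two alkenes and removes the benzyl group, and 7 is cut at C6=C7 to aldehyde 6 (Wittig reaction with a two-carbon ylide whose second carbon is already an acetal). Each arm is thus grown from the function the cycloaddition leaves on it.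

**C4–C5 and C1–C10 (ring A).** Aldehyde 6 is cut into enal 3 and diene 5. This is the only disconnection of the sequence that creates absolute configuration, and it builds the quaternary C5 from two achiral fragments. The forward reaction needs ortho regiochemistry, one enal face and retention of the (E) geometry, and it is indifferent to endo or exo placement of the C4 oxygen.

**The fragments.** Enal 3 is cut at its C=C bond into aldehyde 1 and the formyl-stabilised ylide 2. Diene 5 comes from crotonaldehyde 4 by O-silylation of its dienolate.

## Roads not taken

**Alternative 1:** diazoketone cyclopropanation at a C5 methylene. The cut removes C4–C5 and C4–C19 and leaves a preformed ring B with an exocyclic C5=C19 alkene and a diazoketone on the C10 arm, A2. In the forward step Rh2(OAc)4 generates a carbenoid at C4 that adds across C5=C19 and gives the cyclopropyl ketone A1, in which the cyclopropane is a latent C19 methyl group.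
- Merits: the C8/C9 pair and a vinyl handle on C9 are in place before the key step, so no late radical closure onto a fully substituted carbon is needed. Intramolecular cyclopropanation is among the most dependable ways to build a crowded quaternary carbon, and reductive opening reveals C19.
- Weak points for this target: the trans ring fusion forms only if the tether on C10 reaches the alkene face syn to H10, and the cis-fused tricycle is a real competitor. The C9 vinyl group and allylic C–H bonds compete for the carbenoid. After the key step the oxygen is on C3, not C4, so C18 must be introduced by α-methylation at C4 in competition with C2, and the C3 oxygen must then be removed with the alkene left at C3=C4. A2 itself requires an enantioselective synthesis of a ring B with three contiguous stereocentres.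
- Comparison: A1 does place the side-chain handle earlier and avoids the samarium closure, and in those respects it is the better road. The chosen plan sets against this that absolute configuration and the C5/C10 relationship come from one catalytic step on achiral fragments, that no stereocentre precedes the key step, and that the oxygen left by the cycloaddition sits on the carbon where C18 and the alkene are needed.

**Alternative 2:** biomimetic friedo rearrangement. No ring bond is cut. Shifting C19 back from C5 to C4 and C20 back from C9 to C10 leads to the ent-labdane A4. In the forward step TfOH in a fluorinated alcohol protonates the C8=C17 alkene, and four antiperiplanar 1,2-shifts followed by loss of H3 would give A3.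
- Merits: it is by far the shortest route if the cascade runs to completion. All four stereocentres follow stereospecifically from those of A4, and there is almost no protecting-group traffic.
- Weak points: without an enzyme each cation on the way (C8, C9, C10, C5, C4) can lose a proton, so partially rearranged alkenes are the expected competitors and the relay has to outrun all of them. The last deprotonation must choose H3 over a C18 hydrogen. The C12 acyloxy group can capture the C8 cation. The inexpensive labdanes belong to the normal series, so A4 would need an enantioselective polyene cyclisation, which consumes much of the step advantage.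
- Comparison: in step count this road is better, and that is conceded. The chosen plan offers in return that each stereocentre is set by an identifiable event that can be optimised separately, and that either enantiomeric series is equally accessible from commodity chemicals.

**Alternative 3:** intramolecular Diels–Alder reaction building both rings. The cut removes C5–C10 and C3–C4 and leads to the open-chain triene A6 (diene C10=C1–C2=C3, (E)-enoate C4=C5). In the forward step EtAlCl2 would close rings A and B together to give A5.
- Merits: two rings and the C4/C5/C10 centres form in one step, and the C9 vinyl group is already present.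
- Weak points: the hardest element, the tertiary C8 beside the quaternary C9, must be made in an acyclic precursor, where neither a ring nor an axial methyl group is available for control. The dienophile carbon C5 is the fully substituted β-carbon of the enoate and the diene terminus C10 is neopentylic, so the closure is sterically loaded and the ring fusion rests on a small endo/exo preference. The adduct has its alkene at C1=C2 and an ester at C18, so the 4-methyl-3-ene requires reduction of an ester to a methyl group and an alkene transposition over three carbons.
- Comparison: ring-forming economy is higher here, which is conceded. The chosen plan sets against it a cycloaddition between two small achiral partners under catalyst control, construction of the C8/C9 pair inside a rigid ring, and an oxygen function exactly where the target needs it.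

Key step: step 3

Remarks on the chemistry:
- Clerodane numbering and the α/β convention defined above are used for all intermediates.
- Compound 6 is taken as the endo adduct (C4–O cis to the formyl group). The C4 epimer, if formed, would run through the same steps and converge at ketone 21.
- Compound 7 is expected as a mixture of alkene isomers, both reduced in step 5, so its SMILES carries no alkene geometry.
- Compound 16 is drawn as the 8α-alcohol; C8 becomes trigonal in step 12.

Step 1
Reactants: 1 benzyloxyacetaldehyde; 2 2-(triphenylphosphoranylidene)propanal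
Product: 3 (E)-4-(benzyloxy)-2-methylbut-2-enal
Conditions: toluene, 80 °C (1 in slight excess)
Reagents that add atoms: none
Why: Wittig reaction of a formyl-stabilised ylide with an aldehyde; the stabilised ylide should give the (E)-trisubstituted enal, and the slight excess of 1 limits a second olefination of the product.

Step 2
Reactants: 4 (E)-crotonaldehyde
Product: 5 (E)-1-(tert-butyldimethylsilyloxy)buta-1,3-diene
Conditions: TBSOTf, Et3N, Et2O, 0 °C to rt
Reagents that add atoms: tert-butyldimethylsilyl triflate, CC(C)(C)[Si](C)(C)OS(=O)(=O)C(F)(F)F
Why: Silyl dienol ether formation by γ-deprotonation of the silyl-activated enal; the (E) isomer should predominate and is the only one that can reach the s-cis geometry needed in step 3.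

Step 3
Reactants: 3 (E)-4-(benzyloxy)-2-methylbut-2-enal; 5 (E)-1-(tert-butyldimethylsilyloxy)buta-1,3-diene
Product: 6 (1R,2S,6S)-6-[(benzyloxy)methyl]-2-[(tert-butyldimethylsilyl)oxy]-1-methylcyclohex-3-ene-1-carbaldehyde (ring C1 = C5, C2 = C4, C6 = C10; CHO cis to OTBS and trans to CH2OBn)
Conditions: oxazaborolidinium triflimide from (R)-3,3-diphenyl-1-(o-tolyl)tetrahydro-1H,3H-pyrrolo[1,2-c][1,3,2]oxazaborole and HNTf2 (20 mol %), CH2Cl2, −78 to −40 °C (5 in excess)
Reagents that add atoms: none
Why: The cationic boron Lewis acid binds the formyl oxygen of 3 syn to the formyl hydrogen, which lowers the LUMO and holds the s-trans enal over one aryl ring of the catalyst; 5 then adds to the open face in a concerted, asynchronous, normal-demand Diels–Alder reaction, the closest known type being oxazaborolidinium-catalysed cycloadditions of 2-methyl-2-enals with oxygenated butadienes. Ring A closes by suprafacial [4+2] cycloaddition in which C1–C10 bonding runs ahead of C4–C5 bonding. C5 is set by the catalyst, which on the accepted pre-transition-state model (formyl C–H···O contact, (R)-prolinol-derived ring) leaves open the face that is Re at the formyl carbon and so should give 5R. C10 follows from C5 because the (E) geometry of 3 is carried into the ring, which places C6 and C9 trans. C4 results from the endo position of the formyl group and is a spectator that step 16 erases. Regioselectivity is secured by the donor oxygen of 5, whose remote terminus C1 has the larger HOMO coefficient and meets the β-carbon C10; face selectivity rests on the catalyst alone, and low temperature with excess diene keeps the uncatalysed pathway small.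

Step 4
Reactants: 6 cyclohexene aldehyde
Product: 7 2-{2-[(1R,2S,6S)-6-[(benzyloxy)methyl]-2-[(tert-butyldimethylsilyl)oxy]-1-methylcyclohex-3-en-1-yl]ethenyl}-1,3-dioxolane (mixture of alkene isomers)
Conditions: (1,3-dioxolan-2-ylmethyl)triphenylphosphonium bromide, KOtBu, THF, 0 °C to rt
Reagents that add atoms: (1,3-dioxolan-2-ylmethyl)triphenylphosphonium bromide, [Br-].C1COC(C[P+](c2ccccc2)(c2ccccc2)c2ccccc2)O1
Why: Wittig reaction of the non-enolisable neopentyl aldehyde with a reactive, non-stabilised ylide adds C7 and C8 with C8 already masked as an acetal; alkene geometry is irrelevant because the bond is reduced next.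

Step 5
Reactants: 7 alkenyl dioxolane
Product: 8 {(1S,2R,3S)-3-[(tert-butyldimethylsilyl)oxy]-2-[2-(1,3-dioxolan-2-yl)ethyl]-2-methylcyclohexyl}methanol
Conditions: H2 (1 atm), Pd/C, EtOAc–EtOH, rt
Reagents that add atoms: none
Why: Heterogeneous hydrogenation saturates both disubstituted alkenes and hydrogenolyses the benzyl ether in one operation; the silyl ether and the acetal are inert under neutral conditions, and no stereocentre is created.

Step 6
Reactants: 8 primary alcohol
Product: 9 (1S,2R,3S)-3-[(tert-butyldimethylsilyl)oxy]-2-[2-(1,3-dioxolan-2-yl)ethyl]-2-methylcyclohexane-1-carbaldehyde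
Conditions: Dess–Martin periodinane, pyridine, CH2Cl2, 0 °C to rt
Reagents that add atoms: none
Why: Dess–Martin oxidation under buffered, non-basic conditions should give the aldehyde without epimerising C10, whose equatorial formyl group is in any case the more stable arrangement.

Step 7
Reactants: 9 aldehyde
Product: 10 tert-butyl{[(1S,2R,3R)-3-(2,2-dibromoethenyl)-2-[2-(1,3-dioxolan-2-yl)ethyl]-2-methylcyclohexyl]oxy}dimethylsilane
Conditions: CBr4, PPh3, 2,6-lutidine, CH2Cl2, 0 °C
Reagents that add atoms: carbon tetrabromide, BrC(Br)(Br)Br
Why: Corey–Fuchs dibromo-olefination (Wittig-type reaction of Ph3P=CBr2) adds C11; the lutidine buffer protects the acetal and the silyl ether from adventitious HBr.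

Step 8
Reactants: 10 dibromoalkene
Product: 12 methyl 3-[(1R,2R,3S)-3-[(tert-butyldimethylsilyl)oxy]-2-[2-(1,3-dioxolan-2-yl)ethyl]-2-methylcyclohexyl]prop-2-ynoate, via lithium acetylide 11 (not isolated)
Conditions: n-BuLi (2.1 equiv), THF, −78 °C; then ClCO2Me, −78 to 0 °C
Reagents that add atoms: methyl chloroformate, COC(=O)Cl
Why: Second stage of the Corey–Fuchs sequence: bromine–lithium exchange, carbenoid 1,2-shift and deprotonation give the acetylide, which is acylated in the same flask to install C12.

Step 9
Reactants: 12 ynoate
Product: 14 methyl (2Z)-3-[(1R,2R,3S)-3-[(tert-butyldimethylsilyl)oxy]-2-[2-(1,3-dioxolan-2-yl)ethyl]-2-methylcyclohexyl]but-2-enoate, via alkenylcuprate 13 (not isolated)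
Conditions: Me2CuLi (from MeLi and CuI), THF, −78 °C; aq NH4Cl at −78 °C
Reagents that add atoms: lithium dimethylcuprate, [Li+].C[Cu-]C
Why: Conjugate syn-carbocupration of the ynoate: the methyl group (C20) and copper add cis across C9≡C11 and protonation occurs with retention, so C10 and the ester end cis, which is the (Z)-enoate; the low temperature prevents equilibration through the allenoate.

Step 10
Reactants: 14 (Z)-enoate acetal
Product: 15 methyl (2Z)-3-[(1R,2R,3S)-3-[(tert-butyldimethylsilyl)oxy]-2-methyl-2-(3-oxopropyl)cyclohexyl]but-2-enoate
Conditions: PPTS, acetone–H2O, 50 °C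
Reagents that add atoms: water, O
Why: Mild acid-catalysed acetal hydrolysis releases the C8 aldehyde; a hindered secondary silyl ether and the conjugated ester should tolerate PPTS in wet acetone.

Step 11
Reactants: 15 aldehyde (Z)-enoate
Product: 16 methyl 4β-[(tert-butyldimethylsilyl)oxy]-8α-hydroxy-13,14,15,16,17,18-hexanorclerodan-12-oate (trans-decalin; 5α-CH3, 9α-CH3, 9β-CH2CO2Me, 10β-H)
Conditions: SmI2 (2.5 equiv), THF–MeOH, −78 to 0 °C, high dilution
Reagents that add atoms: none
Why: SmI2-mediated ketyl–olefin radical cyclisation, 6-exo-trig: the C8 ketyl adds to the β-carbon C9 of the enoate and the resulting α-ester radical is reduced and protonated. Allylic 1,3-strain in the (Z)-enoate holds H10 in the alkene plane, so the tethered ketyl attacks the face that leaves C20 anti to H10 (axial, α) and C11 equatorial (β), through a chair that is trans-fused to ring A. The bulky oxygen–samarium group should take the equatorial position (8α), but this centre is erased in step 12.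

Step 12
Reactants: 16 hydroxy ester
Product: 17 methyl 4β-[(tert-butyldimethylsilyl)oxy]-8-oxo-13,14,15,16,17,18-hexanorclerodan-12-oate
Conditions: Dess–Martin periodinane, CH2Cl2, rt
Reagents that add atoms: none
Why: Dess–Martin oxidation of the hindered secondary alcohol to the C8 ketone; the quaternary C9 and the ester are unaffected.

Step 13
Reactants: 17 keto ester
Product: 18 methyl 4β-[(tert-butyldimethylsilyl)oxy]-13,14,15,16,18-pentanorclerod-8(17)-en-12-oate
Conditions: Zn, CH2Br2, TiCl4, THF–CH2Cl2, 0 °C to rt
Reagents that add atoms: dibromomethane, BrCBr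
Why: Takai–Lombardo methylenation: the non-basic geminal dimetal reagent methylenates hindered, enolisable ketones and leaves esters untouched, and it adds C17.

Step 14
Reactants: 18 exocyclic alkene
Product: 19 methyl 4β-[(tert-butyldimethylsilyl)oxy]-13,14,15,16,18-pentanorclerodan-12-oate (8α-CH3)
Conditions: H2 (1 atm), Pd/C, EtOAc, rt
Reagents that add atoms: none
Why: Catalytic hydrogenation of the 1,1-disubstituted alkene; the axial C20 methyl on the neighbouring C9 shields the α face, so hydrogen should reach C8 from the β face and C17 becomes equatorial (α), cis to C20 (8R).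

Step 15
Reactants: 19 silyl ether
Product: 20 methyl 4β-hydroxy-13,14,15,16,18-pentanorclerodan-12-oate
Conditions: HF (aq), MeCN, rt
Reagents that add atoms: none
Why: Fluoride-mediated cleavage of the hindered axial silyl ether; the conditions are compatible with the ester and there is no alkene to isomerise.

Step 16
Reactants: 20 secondary alcohol
Product: 21 methyl 4-oxo-13,14,15,16,18-pentanorclerodan-12-oate
Conditions: Dess–Martin periodinane, CH2Cl2, rt
Reagents that add atoms: none
Why: Dess–Martin oxidation of the axial alcohol gives the C4 ketone and removes the spectator stereocentre.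

Step 17
Reactants: 21 ketone
Product: 23 methyl 4-[(trifluoromethylsulfonyl)oxy]-13,14,15,16,18-pentanorclerod-3-en-12-oate, via potassium enolate 22 (not isolated)
Conditions: KN(SiMe3)2, THF, −78 °C; then PhNTf2, −78 to 0 °C
Reagents that add atoms: N-phenylbis(trifluoromethanesulfonimide), O=S(=O)(N(c1ccccc1)S(=O)(=O)C(F)(F)F)C(F)(F)F
Why: Enol triflate formation by kinetic enolisation and O-sulfonylation; only C3 carries α-hydrogens because C5 is quaternary, so a single regioisomer can form, and the ester is far less acidic than the ketone at −78 °C.

Step 18
Reactants: 23 enol triflate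
Product: 24 methyl 13,14,15,16-tetranorclerod-3-en-12-oate
Conditions: MeZnCl, Pd(PPh3)4 (5 mol %), THF, rt to 50 °C
Reagents that add atoms: methylzinc chloride, C[Zn]Cl
Why: Negishi cross-coupling of the alkenyl triflate with a methylzinc reagent installs C18 with the alkene fixed at C3=C4; the organozinc tolerates the ester.

Step 19
Reactants: 24 ester
Product: 25 13,14,15,16-tetranorclerod-3-en-12-ol
Conditions: LiAlH4, Et2O, 0 °C
Reagents that add atoms: none
Why: Hydride reduction of the ester to the primary alcohol; the isolated trisubstituted alkene is inert.

Step 20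
Reactants: 25 primary alcohol
Product: 26 12-iodo-13,14,15,16-tetranorclerod-3-ene
Conditions: I2, PPh3, imidazole, CH2Cl2, 0 °C to rt
Reagents that add atoms: iodine, II
Why: Appel-type iodination: SN2 displacement of the oxyphosphonium group at the unhindered primary carbon.

Step 21
Reactants: 27 but-2-yne-1,4-diol
Product: 28 4-[(tert-butyldimethylsilyl)oxy]but-2-yn-1-ol
Conditions: TBSCl, imidazole, THF, 0 °C (27 in threefold excess)
Reagents that add atoms: tert-butyldimethylsilyl chloride, CC(C)(C)[Si](C)(C)Cl
Why: Statistical monosilylation with the inexpensive diol in excess, which suppresses the bis-ether.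

Step 22
Reactants: 28 alkynol
Product: 30 (Z)-4-[(tert-butyldimethylsilyl)oxy]-3-iodobut-2-en-1-ol, via cyclic alkenylalanate 29 (not isolated)
Conditions: NaAlH2(OCH2CH2OMe)2, THF, 0 °C; then I2, −78 °C
Reagents that add atoms: iodine, II
Why: Hydroxyl-directed trans-hydroalumination of the propargylic alcohol followed by iodinolysis with retention: hydride is delivered to the future C14 and aluminium to the future C13, so iodine ends cis to the hydroxymethyl group. Low temperature keeps the alanate from expelling the silyloxy group.

Step 23
Reactants: 30 iodo alcohol; 31 icosanoic acid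
Product: 32 (Z)-4-[(tert-butyldimethylsilyl)oxy]-3-iodobut-2-en-1-yl icosanoate
Conditions: EDC·HCl, DMAP, CH2Cl2, rt
Reagents that add atoms: none
Why: Carbodiimide/DMAP (Steglich) esterification of the primary allylic alcohol with the fatty acid.

Step 24
Reactants: 26 decalin iodide; 32 alkenyl iodide
Product: 34 (13E)-16-[(tert-butyldimethylsilyl)oxy]cleroda-3,13-dien-15-yl icosanoate, via alkylzinc iodide 33 (not isolated)
Conditions: Zn dust, LiCl, THF, 40 °C; then 32, PdCl2(dppf) (5 mol %), THF, rt
Reagents that add atoms: none
Why: Negishi sp3–sp2 cross-coupling: zinc inserts into the primary C–I bond of 26 and the alkylzinc couples with the alkenyl iodide with retention of geometry, so C12 ends cis to C15. The bidentate dppf ligand favours reductive elimination over β-hydride elimination, and oxidative addition to the C–I bond should outpace ionisation of the allylic ester.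

Step 25
Reactants: 34 silyl ether
Product: 35 (13E)-16-hydroxycleroda-3,13-dien-15-yl icosanoate, (5R,8R,9S,10R)
Conditions: HF·pyridine, THF–pyridine, 0 °C
Reagents that add atoms: none
Why: Fluoride cleavage of the primary allylic silyl ether under weakly acidic conditions; the ester cannot migrate to O16 because the two oxygens are trans across the alkene.

## Compound list

1 | benzyloxyacetaldehyde | O=CCOCc1ccccc1 | starting material
2 | 2-(triphenylphosphoranylidene)propanal | CC(C=O)=P(c1ccccc1)(c1ccccc1)c1ccccc1 | starting material
3 | (E)-4-(benzyloxy)-2-methylbut-2-enal | O=C/C(C)=C/COCc1ccccc1 | intermediate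
4 | (E)-crotonaldehyde | C/C=C/C=O | starting material
5 | (E)-1-(tert-butyldimethylsilyloxy)buta-1,3-diene | C=C/C=C/O[Si](C)(C)C(C)(C)C | intermediate
6 | (1R,2S,6S)-6-[(benzyloxy)methyl]-2-[(tert-butyldimethylsilyl)oxy]-1-methylcyclohex-3-ene-1-carbaldehyde | O=C[C@@]1(C)[C@@H](O[Si](C)(C)C(C)(C)C)C=CC[C@@H]1COCc1ccccc1 | intermediate
7 | 2-{2-[(1R,2S,6S)-6-[(benzyloxy)methyl]-2-[(tert-butyldimethylsilyl)oxy]-1-methylcyclohex-3-en-1-yl]ethenyl}-1,3-dioxolane (alkene isomers) | O1CCOC1C=C[C@@]2(C)[C@@H](O[Si](C)(C)C(C)(C)C)C=CC[C@@H]2COCc3ccccc3 | intermediate
8 | {(1S,2R,3S)-3-[(tert-butyldimethylsilyl)oxy]-2-[2-(1,3-dioxolan-2-yl)ethyl]-2-methylcyclohexyl}methanol | O1CCOC1CC[C@@]2(C)[C@@H](O[Si](C)(C)C(C)(C)C)CCC[C@@H]2CO | intermediate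
9 | (1S,2R,3S)-3-[(tert-butyldimethylsilyl)oxy]-2-[2-(1,3-dioxolan-2-yl)ethyl]-2-methylcyclohexane-1-carbaldehyde | O1CCOC1CC[C@@]2(C)[C@@H](O[Si](C)(C)C(C)(C)C)CCC[C@@H]2C=O | intermediate
10 | tert-butyl{[(1S,2R,3R)-3-(2,2-dibromoethenyl)-2-[2-(1,3-dioxolan-2-yl)ethyl]-2-methylcyclohexyl]oxy}dimethylsilane | O1CCOC1CC[C@@]2(C)[C@@H](O[Si](C)(C)C(C)(C)C)CCC[C@@H]2C=C(Br)Br | intermediate
11 | lithium acetylide of 10 (C9≡C11–Li; not isolated) | O1CCOC1CC[C@@]2(C)[C@@H](O[Si](C)(C)C(C)(C)C)CCC[C@@H]2C#C[Li] | intermediate
12 | methyl 3-[(1R,2R,3S)-3-[(tert-butyldimethylsilyl)oxy]-2-[2-(1,3-dioxolan-2-yl)ethyl]-2-methylcyclohexyl]prop-2-ynoate | O1CCOC1CC[C@@]2(C)[C@@H](O[Si](C)(C)C(C)(C)C)CCC[C@@H]2C#CC(=O)OC | intermediate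
13 | lithium methyl(alkenyl)cuprate from 12 (Cu on C11, cis to C20; not isolated) | [Li+].O1CCOC1CC[C@@]2(C)[C@@H](O[Si](C)(C)C(C)(C)C)CCC[C@@H]2/C(C)=C(/[Cu-]C)C(=O)OC | intermediate
14 | methyl (2Z)-3-[(1R,2R,3S)-3-[(tert-butyldimethylsilyl)oxy]-2-[2-(1,3-dioxolan-2-yl)ethyl]-2-methylcyclohexyl]but-2-enoate | O1CCOC1CC[C@@]2(C)[C@@H](O[Si](C)(C)C(C)(C)C)CCC[C@@H]2/C(C)=C\C(=O)OC | intermediate
15 | methyl (2Z)-3-[(1R,2R,3S)-3-[(tert-butyldimethylsilyl)oxy]-2-methyl-2-(3-oxopropyl)cyclohexyl]but-2-enoate | O=CCC[C@@]1(C)[C@@H](O[Si](C)(C)C(C)(C)C)CCC[C@@H]1/C(C)=C\C(=O)OC | intermediate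
16 | methyl 4β-[(tert-butyldimethylsilyl)oxy]-8α-hydroxy-13,14,15,16,17,18-hexanorclerodan-12-oate | COC(=O)C[C@@]1(C)[C@H](O)CC[C@@]2(C)[C@@H](O[Si](C)(C)C(C)(C)C)CCC[C@H]12 | intermediate
17 | methyl 4β-[(tert-butyldimethylsilyl)oxy]-8-oxo-13,14,15,16,17,18-hexanorclerodan-12-oate | COC(=O)C[C@@]1(C)C(=O)CC[C@@]2(C)[C@@H](O[Si](C)(C)C(C)(C)C)CCC[C@H]12 | intermediate
18 | methyl 4β-[(tert-butyldimethylsilyl)oxy]-13,14,15,16,18-pentanorclerod-8(17)-en-12-oate | COC(=O)C[C@@]1(C)C(=C)CC[C@@]2(C)[C@@H](O[Si](C)(C)C(C)(C)C)CCC[C@H]12 | intermediate
19 | methyl 4β-[(tert-butyldimethylsilyl)oxy]-13,14,15,16,18-pentanorclerodan-12-oate | COC(=O)C[C@@]1(C)[C@H](C)CC[C@@]2(C)[C@@H](O[Si](C)(C)C(C)(C)C)CCC[C@H]12 | intermediate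
20 | methyl 4β-hydroxy-13,14,15,16,18-pentanorclerodan-12-oate | COC(=O)C[C@@]1(C)[C@H](C)CC[C@@]2(C)[C@@H](O)CCC[C@H]12 | intermediate
21 | methyl 4-oxo-13,14,15,16,18-pentanorclerodan-12-oate | COC(=O)C[C@@]1(C)[C@H](C)CC[C@@]2(C)C(=O)CCC[C@H]12 | intermediate
22 | potassium C3=C4 enolate of 21 (not isolated) | COC(=O)C[C@@]1(C)[C@H](C)CC[C@@]2(C)C([O-])=CCC[C@H]12.[K+] | intermediate
23 | methyl 4-[(trifluoromethylsulfonyl)oxy]-13,14,15,16,18-pentanorclerod-3-en-12-oate | COC(=O)C[C@@]1(C)[C@H](C)CC[C@@]2(C)C(OS(=O)(=O)C(F)(F)F)=CCC[C@H]12 | intermediate
24 | methyl 13,14,15,16-tetranorclerod-3-en-12-oate | COC(=O)C[C@@]1(C)[C@H](C)CC[C@@]2(C)C(C)=CCC[C@H]12 | intermediate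
25 | 13,14,15,16-tetranorclerod-3-en-12-ol | OCC[C@@]1(C)[C@H](C)CC[C@@]2(C)C(C)=CCC[C@H]12 | intermediate
26 | 12-iodo-13,14,15,16-tetranorclerod-3-ene | ICC[C@@]1(C)[C@H](C)CC[C@@]2(C)C(C)=CCC[C@H]12 | intermediate
27 | but-2-yne-1,4-diol | OCC#CCO | starting material
28 | 4-[(tert-butyldimethylsilyl)oxy]but-2-yn-1-ol | OCC#CCO[Si](C)(C)C(C)(C)C | intermediate
29 | sodium cyclic alkenylalanate from 28 (not isolated) | [Na+].COCCO[Al-]1(OCCOC)OCC=C1CO[Si](C)(C)C(C)(C)C | intermediate
30 | (Z)-4-[(tert-butyldimethylsilyl)oxy]-3-iodobut-2-en-1-ol | OC/C=C(\I)CO[Si](C)(C)C(C)(C)C | intermediate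
31 | icosanoic acid | CCCCCCCCCCCCCCCCCCCC(=O)O | starting material
32 | (Z)-4-[(tert-butyldimethylsilyl)oxy]-3-iodobut-2-en-1-yl icosanoate | CCCCCCCCCCCCCCCCCCCC(=O)OC/C=C(\I)CO[Si](C)(C)C(C)(C)C | intermediate
33 | alkylzinc iodide from 26 (not isolated) | I[Zn]CC[C@@]1(C)[C@H](C)CC[C@@]2(C)C(C)=CCC[C@H]12 | intermediate
34 | (13E)-16-[(tert-butyldimethylsilyl)oxy]cleroda-3,13-dien-15-yl icosanoate | CCCCCCCCCCCCCCCCCCCC(=O)OC/C=C(/CO[Si](C)(C)C(C)(C)C)CC[C@@]1(C)[C@H](C)CC[C@@]2(C)C(C)=CCC[C@H]12 | intermediate
35 | (13E)-16-hydroxycleroda-3,13-dien-15-yl icosanoate, (5R,8R,9S,10R) | CCCCCCCCCCCCCCCCCCCC(=O)OC/C=C(/CO)CC[C@@]1(C)[C@H](C)CC[C@@]2(C)C(C)=CCC[C@H]12 | target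

## Step count and least certain steps

Total step count: 25. Longest linear sequence: 21 steps (steps 1, 3 to 20, 24 and 25). Steps 2 and 21 to 23 prepare the diene and the side-chain fragment.

**Step 3 (key step).** Enal 3 is trisubstituted and therefore a slow dienophile, while the catalyst is a strong acid and 5 is a silyl dienol ether. The likely failures are protodesilylation of the diene, Mukaiyama-type addition of the diene to the activated formyl group instead of cycloaddition, and erosion of enantioselectivity by an achiral silyl cation released in these side reactions. If only the facial sense were opposite to the model, the antipodal catalyst would be used. The fallback moves stereocontrol from the catalyst to an auxiliary on an acid-stable dienyl ester. It sets out from 4 and 3.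
- Crotonaldehyde 4 is converted through its potassium dienolate (KOtBu, THF, −78 °C) and (S)-O-methylmandeloyl chloride into (E)-buta-1,3-dien-1-yl (S)-2-methoxy-2-phenylacetate F1.
- BF3·OEt2-promoted cycloaddition of F1 with 3 should give the mandelate analogue of 6, cyclohexene aldehyde F2. Its diastereomer with the opposite ring configuration is separable by chromatography, so the absolute configuration is secured whichever diastereomer predominates.
- Wittig reaction as in step 4 gives the alkenyl dioxolane F3.
- Methanolysis (K2CO3, MeOH), carried out only now that the aldehyde is consumed and retro-aldol cleavage is impossible, gives the allylic alcohol F4.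
- Silylation (TBSOTf, 2,6-lutidine) returns to the route at 7.

**Step 11.** Attack of the ketyl on the fully substituted β-carbon creates a syn-diaxial methyl pair and is slow, so reduction of the ketyl to the primary alcohol and pinacol coupling can overtake ring closure. A cis hydroxy ester would also lactonise and block step 12. The fallback replaces the ketyl radical anion by a neutral, nucleophilic acyl radical, which delivers the ketone directly. It sets out from 15.
- Pinnick oxidation (NaClO2, NaH2PO4, 2-methylbut-2-ene) of 15 gives the carboxylic acid F5.
- PhSeSePh and PBu3 convert F5 into the phenyl selenoester F6.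
- Bu3SnH with AIBN in benzene at 80 °C under slow addition should effect 6-exo acyl radical cyclisation under the same allylic-strain control and return to the route at 17, bypassing 16.

**Step 14.** The β face of the exocyclic alkene is only moderately more open than the α face, so facial selectivity may be insufficient, and the double bond may migrate into the ring on the catalyst surface before it is reduced. The fallback replaces surface syn-addition by stepwise hydrogen-atom transfer (Mn(dpm)3, PhSiH3, tert-butyl hydroperoxide, isopropanol, rt). The tertiary C8 radical is then quenched under product-stability control to give the equatorial methyl group. It sets out from 18 and returns at 19 without a new compound.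

**Step 24.** Zerovalent palladium can ionise the allylic icosanoate to a π-allyl complex. The consequences would be loss or transposition of the acyloxy group and scrambling of the C13=C14 geometry, and the risk is greatest once the alkenyl iodide is consumed. The fallback introduces the acyl group after the C–C bond. It sets out from 30 and 26.
- Alcohol 30 is protected with 4-methoxybenzyl trichloroacetimidate and catalytic acid to give the PMB ether F7.
- Alkylzinc 33 (from 26, as in step 24) is coupled with F7 under the same palladium catalysis to give the coupled PMB ether F8.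
- DDQ in wet CH2Cl2 frees the C15 alcohol F9.
- Esterification with 31 (EDC·HCl, DMAP) returns to the route at 34.

## Further compounds

F1 | step 3 | (E)-buta-1,3-dien-1-yl (S)-2-methoxy-2-phenylacetate | C=C/C=C/OC(=O)[C@@H](OC)c1ccccc1
F2 | step 3 | (1S,5S,6R)-5-[(benzyloxy)methyl]-6-formyl-6-methylcyclohex-2-en-1-yl (S)-2-methoxy-2-phenylacetate (ring configured as in 6) | O=C[C@@]1(C)[C@@H](OC(=O)[C@@H](OC)c2ccccc2)C=CC[C@@H]1COCc1ccccc1
F3 | step 3 | mandelate analogue of 7 (C4 ester in place of the silyl ether; alkene isomers) | O1CCOC1C=C[C@@]2(C)[C@@H](OC(=O)[C@@H](OC)c3ccccc3)C=CC[C@@H]2COCc4ccccc4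
F4 | step 3 | desilyl analogue of 7 (free 4β-hydroxyl; alkene isomers) | O1CCOC1C=C[C@@]2(C)[C@@H](O)C=CC[C@@H]2COCc3ccccc3
F5 | step 11 | 3-[(1R,2S,6R)-2-[(tert-butyldimethylsilyl)oxy]-6-[(2Z)-4-methoxy-4-oxobut-2-en-2-yl]-1-methylcyclohexyl]propanoic acid | OC(=O)CC[C@@]1(C)[C@@H](O[Si](C)(C)C(C)(C)C)CCC[C@@H]1/C(C)=C\C(=O)OC
F6 | step 11 | Se-phenyl selenoester of F5 | O=C([Se]c1ccccc1)CC[C@@]2(C)[C@@H](O[Si](C)(C)C(C)(C)C)CCC[C@@H]2/C(C)=C\C(=O)OC
F0 | step 14 | none | none
F7 | step 24 | (Z)-tert-butyl({2-iodo-4-[(4-methoxybenzyl)oxy]but-2-en-1-yl}oxy)dimethylsilane | COc1ccc(COC/C=C(\I)CO[Si](C)(C)C(C)(C)C)cc1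
F8 | step 24 | (13E)-16-[(tert-butyldimethylsilyl)oxy]-15-[(4-methoxybenzyl)oxy]cleroda-3,13-diene | COc1ccc(COC/C=C(/CO[Si](C)(C)C(C)(C)C)CC[C@@]2(C)[C@H](C)CC[C@@]3(C)C(C)=CCC[C@H]23)cc1
F9 | step 24 | (13E)-16-[(tert-butyldimethylsilyl)oxy]cleroda-3,13-dien-15-ol | OC/C=C(/CO[Si](C)(C)C(C)(C)C)CC[C@@]1(C)[C@H](C)CC[C@@]2(C)C(C)=CCC[C@H]12
A1 | alternative 1 | 3-oxo-4,19-cyclo-13,14,15,16,18-pentanorclerod-11-ene | C=C[C@@]1(C)[C@H](C)CC[C@@]23C[C@@H]2C(=O)CC[C@H]13
A2 | alternative 1 | 4-diazo-3-oxo-4,5-seco-13,14,15,16,18-pentanorcleroda-5(19),11-diene | C=C[C@@]1(C)[C@H](C)CCC(=C)[C@@H]1CCC(=O)C=[N+]=[N-]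
A3 | alternative 2 | 13,14,15,16-tetranorclerod-3-en-12-yl pivalate | CC(C)(C)C(=O)OCC[C@@]1(C)[C@H](C)CC[C@@]2(C)C(C)=CCC[C@H]12
A4 | alternative 2 | 13,14,15,16-tetranor-ent-labd-8(17)-en-12-yl pivalate | CC(C)(C)C(=O)OCC[C@@H]1C(=C)CC[C@@H]2C(C)(C)CCC[C@@]12C
A5 | alternative 3 | methyl 13,14,15,16-tetranorcleroda-1,11-dien-18-oate | C=C[C@@]1(C)[C@H](C)CC[C@@]2(C)[C@H](C(=O)OC)CC=C[C@H]12
A6 | alternative 3 | methyl (2E,8E)-7-ethenyl-3,6,7-trimethylundeca-2,8,10-trienoate (C8 and C9 configured as in 35) | COC(=O)/C=C(\C)CC[C@@H](C)[C@](C)(C=C)/C=C/C=C
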